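**Plan**

- Chain numbering: ArC7H2–C8H(C9H3)–C8′H(C9′H3)–C7′H2Ar. Retrosynthetically C9 is raised to a carboxyl and C7′ to a benzylic C–O, which closes a γ-lactone (O–C9(=O)–C8–C8′–C7′) holding both stereocentres in a five-membered ring. In that ring a trans-3,4 pair corresponds to the meso pair of the open chain.
- Cuts, in order: the lactone back from the chain, then C7–C8 and C8′–C9′ together (benzyl bromide, methyl cuprate), then C8=C8′ (metathesis), the ester C–O and C7′–C8′ (vinyl Grignard). Both aryl halves come from O-benzylsyringaldehyde.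
- Forward: the butenolide is closed by RCM (the only ring closure) and the three-component step joins the two halves on it. Hydrogenolysis then opens the ring and frees the phenols, and C9 is taken from CO2H through CH2OH and CH2I to CH3.
- Stereochemistry: the C7′ aryl group sends methyl to the opposite face of C8′, and that methyl sends the benzyl group to the opposite face of C8. C7′ later becomes CH2.

Key step: step 7

Assumption: the (R,S) pair in the target SMILES sits on a chain with identical ends, so the target is the achiral meso compound; all chiral intermediates are therefore made as racemates and drawn as one enantiomer.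

**Route**

Step 1
Reactants: 1 syringaldehyde
Product: 2 4-(benzyloxy)-3,5-dimethoxybenzaldehyde
Conditions: BnBr, K2CO3, DMF, 60 °C
Reagents that add atoms: benzyl bromide, BrCc1ccccc1
Why: Williamson ether synthesis; the phenoxide of the acidic 4-OH is O-alkylated by SN2 while the aldehyde is inert to carbonate.

Step 2
Reactants: 2 4-(benzyloxy)-3,5-dimethoxybenzaldehyde; 3 vinylmagnesium bromide
Product: 4 rac-1-[4-(benzyloxy)-3,5-dimethoxyphenyl]prop-2-en-1-ol
Conditions: THF, −78 → 0 °C; sat. aq. NH4Cl
Reagents that add atoms: none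
Why: Grignard 1,2-addition to a non-enolisable aryl aldehyde forms C7′–C8′; the carbinol centre arises racemic, which suffices because it is erased in step 8.

Step 3
Reactants: 4 rac-1-[4-(benzyloxy)-3,5-dimethoxyphenyl]prop-2-en-1-ol; 5 acryloyl chloride
Product: 6 rac-1-[4-(benzyloxy)-3,5-dimethoxyphenyl]prop-2-en-1-yl prop-2-enoate
Conditions: Et3N, DMAP (cat.), CH2Cl2, −20 → 0 °C
Reagents that add atoms: none
Why: DMAP-catalysed O-acylation of the secondary alcohol under cold, basic conditions that should avoid ionisation of the allylic benzylic C–O bond; the carbinol centre is not touched.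

Step 4
Reactants: 6 rac-1-[4-(benzyloxy)-3,5-dimethoxyphenyl]prop-2-en-1-yl prop-2-enoate
Product: 7 rac-5-[4-(benzyloxy)-3,5-dimethoxyphenyl]furan-2(5H)-one
Conditions: Grubbs II (5 mol %), CH2Cl2 (0.01 M), 40 °C
Reagents that add atoms: none
Why: Ring-closing metathesis of the allyl acrylate closes the five-membered unsaturated lactone by forming C8=C8′ with loss of ethylene; the second-generation ruthenium carbene accepts the electron-poor acrylate.

Step 5
Reactants: 2 4-(benzyloxy)-3,5-dimethoxybenzaldehyde
Product: 8 [4-(benzyloxy)-3,5-dimethoxyphenyl]methanol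
Conditions: NaBH4, MeOH–THF, 0 °C
Reagents that add atoms: none
Why: Borohydride reduction of the aldehyde, the only reducible group present.

Step 6
Reactants: 8 [4-(benzyloxy)-3,5-dimethoxyphenyl]methanol
Product: 9 2-(benzyloxy)-5-(bromomethyl)-1,3-dimethoxybenzene
Conditions: PBr3, Et2O, 0 °C
Reagents that add atoms: phosphorus tribromide, BrP(Br)Br
Why: The primary benzylic alcohol is activated as its bromophosphite ester and displaced by bromide (SN2); aryl ethers are inert at 0 °C.

Step 7
Reactants: 7 rac-5-[4-(benzyloxy)-3,5-dimethoxyphenyl]furan-2(5H)-one; 9 2-(benzyloxy)-5-(bromomethyl)-1,3-dimethoxybenzene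
Product: 11 rac-(3S,4S,5S)-3-[4-(benzyloxy)-3,5-dimethoxybenzyl]-5-[4-(benzyloxy)-3,5-dimethoxyphenyl]-4-methyldihydrofuran-2(3H)-one, via lithium lactone enolate 10 (not isolated)
Conditions: MeLi (2.6 equiv), CuI (1.3 equiv), Et2O, 0 °C; 7, THF, −78 °C; then HMPA, 9 (2.5 equiv), −78 → −20 °C; aq. NH4Cl–NH3
Reagents that add atoms: lithium dimethylcuprate, [Li+].C[Cu-]C
Why: The Gilman reagent forms a d–π* complex with the enoate of 7 and, through a Cu(III) β-cuprio enolate and reductive elimination, transfers methyl to C8′ (ring C4) to give lithium enolate 10, which HMPA makes reactive enough for SN2 C-alkylation at C8 (ring C3) by the benzylic bromide 9. The closest known reaction type is the three-component conjugate addition and enolate trapping of γ-substituted butenolides used for trans-α,β-disubstituted lignan lactones. No ring is closed; the step forms the C8′–C9′ and C7–C8 bonds on the existing lactone. The C8′ centre is controlled by the C7′ aryl group, which blocks its own face of the flat butenolide so that methyl enters anti (4,5-trans), and the C8 centre is controlled by the new C8′ methyl, which directs the electrophile to the opposite enolate face (3,4-trans). The step needs 1,4-addition rather than deprotonation of the acidic C7′–H and C- rather than O-alkylation, which the soft, weakly basic cuprate at −78 °C and the soft benzylic bromide in excess should secure. If the kinetic trans/cis ratio at C8 is insufficient, the lactone α-centre can be equilibrated with base towards the more stable all-trans isomer.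

Step 8
Reactants: 11 rac-(3S,4S,5S)-3-[4-(benzyloxy)-3,5-dimethoxybenzyl]-5-[4-(benzyloxy)-3,5-dimethoxyphenyl]-4-methyldihydrofuran-2(3H)-one
Product: 12 rac-(2S,3R)-2-(4-hydroxy-3,5-dimethoxybenzyl)-4-(4-hydroxy-3,5-dimethoxyphenyl)-3-methylbutanoic acid
Conditions: H2 (4 atm), 10% Pd/C, AcOH–EtOAc, 40 °C
Reagents that add atoms: none
Why: Catalytic hydrogenolysis cleaves all three benzylic C–O bonds (two aryl benzyl ethers and the lactone C7′–O bond next to the electron-rich ring) to give the ring-opened acid; C8 and C8′ are not benzylic and keep their configuration, while C7′ becomes CH2.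

Step 9
Reactants: 12 rac-(2S,3R)-2-(4-hydroxy-3,5-dimethoxybenzyl)-4-(4-hydroxy-3,5-dimethoxyphenyl)-3-methylbutanoic acid
Product: 13 rac-(2S,3R)-2-(4-hydroxy-3,5-dimethoxybenzyl)-4-(4-hydroxy-3,5-dimethoxyphenyl)-3-methylbutan-1-ol
Conditions: BH3·THF (6 equiv), THF, 0 °C → rt; MeOH
Reagents that add atoms: none
Why: Borane reduces the carboxylic acid through an acyloxyborane, the phenols only form aryl borates that methanol cleaves, and the non-basic medium should leave the α-centre C8 unepimerised.

Step 10
Reactants: 13 rac-(2S,3R)-2-(4-hydroxy-3,5-dimethoxybenzyl)-4-(4-hydroxy-3,5-dimethoxyphenyl)-3-methylbutan-1-ol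
Product: 14 rac-4,4'-[(2S,3R)-2-(iodomethyl)-3-methylbutane-1,4-diyl]bis(2,6-dimethoxyphenol)
Conditions: PPh3, I2, imidazole, CH2Cl2, 0 °C → rt
Reagents that add atoms: iodine, II
Why: Appel-type (Garegg–Samuelsson) iodination; the primary alkoxyphosphonium ion is displaced by iodide (SN2) at non-stereogenic C9, phenols cannot be displaced at sp2 carbon and return on work-up, and all ring positions ortho and para to OH are blocked against iodination.

Step 11
Reactants: 14 rac-4,4'-[(2S,3R)-2-(iodomethyl)-3-methylbutane-1,4-diyl]bis(2,6-dimethoxyphenol)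
Product: 15 4,4'-[(2R,3S)-2,3-dimethylbutane-1,4-diyl]bis(2,6-dimethoxyphenol)
Conditions: Bu3SnH, AIBN (cat.), toluene, 80 °C
Reagents that add atoms: none
Why: Radical chain hydrodeiodination; the stannyl radical abstracts iodine and the primary C9 radical takes hydrogen from Sn–H, the neutral medium avoids phenoxide formation and intramolecular alkylation, and no stereocentre is involved, so the meso pair set in step 7 is delivered unchanged.

**Compound list**

1 | syringaldehyde | COc1cc(C=O)cc(OC)c1O | starting material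
2 | 4-(benzyloxy)-3,5-dimethoxybenzaldehyde | COc1cc(C=O)cc(OC)c1OCc1ccccc1 | intermediate
3 | vinylmagnesium bromide | C=C[Mg]Br | starting material
4 | rac-1-[4-(benzyloxy)-3,5-dimethoxyphenyl]prop-2-en-1-ol (S enantiomer drawn) | O[C@H](c1cc(OC)c(OCc2ccccc2)c(OC)c1)C=C | intermediate
5 | acryloyl chloride | C=CC(Cl)=O | starting material
6 | rac-1-[4-(benzyloxy)-3,5-dimethoxyphenyl]prop-2-en-1-yl prop-2-enoate (S enantiomer drawn) | C=CC(=O)O[C@H](c1cc(OC)c(OCc2ccccc2)c(OC)c1)C=C | intermediate
7 | rac-5-[4-(benzyloxy)-3,5-dimethoxyphenyl]furan-2(5H)-one (S enantiomer drawn) | O=C1O[C@H](c2cc(OC)c(OCc3ccccc3)c(OC)c2)C=C1 | intermediate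
8 | [4-(benzyloxy)-3,5-dimethoxyphenyl]methanol | OCc1cc(OC)c(OCc2ccccc2)c(OC)c1 | intermediate
9 | 2-(benzyloxy)-5-(bromomethyl)-1,3-dimethoxybenzene | COc1cc(CBr)cc(OC)c1OCc1ccccc1 | intermediate
10 | lithium rac-(4S,5S)-5-[4-(benzyloxy)-3,5-dimethoxyphenyl]-4-methyl-4,5-dihydrofuran-2-olate (4,5-trans enolate; not isolated) | [Li+].[O-]C1=C[C@H](C)[C@@H](c2cc(OC)c(OCc3ccccc3)c(OC)c2)O1 | intermediate
11 | rac-(3S,4S,5S)-3-[4-(benzyloxy)-3,5-dimethoxybenzyl]-5-[4-(benzyloxy)-3,5-dimethoxyphenyl]-4-methyldihydrofuran-2(3H)-one (3,4-trans-4,5-trans) | O=C1O[C@H](c2cc(OC)c(OCc3ccccc3)c(OC)c2)[C@@H](C)[C@@H]1Cc1cc(OC)c(OCc2ccccc2)c(OC)c1 | intermediate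
12 | rac-(2S,3R)-2-(4-hydroxy-3,5-dimethoxybenzyl)-4-(4-hydroxy-3,5-dimethoxyphenyl)-3-methylbutanoic acid | OC(=O)[C@@H](Cc1cc(OC)c(O)c(OC)c1)[C@H](C)Cc1cc(OC)c(O)c(OC)c1 | intermediate
13 | rac-(2S,3R)-2-(4-hydroxy-3,5-dimethoxybenzyl)-4-(4-hydroxy-3,5-dimethoxyphenyl)-3-methylbutan-1-ol | OC[C@@H](Cc1cc(OC)c(O)c(OC)c1)[C@H](C)Cc1cc(OC)c(O)c(OC)c1 | intermediate
14 | rac-4,4'-[(2S,3R)-2-(iodomethyl)-3-methylbutane-1,4-diyl]bis(2,6-dimethoxyphenol) | IC[C@@H](Cc1cc(OC)c(O)c(OC)c1)[C@H](C)Cc1cc(OC)c(O)c(OC)c1 | intermediate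
15 | 4,4'-[(2R,3S)-2,3-dimethylbutane-1,4-diyl]bis(2,6-dimethoxyphenol) (meso; CNP0314108.1) | COc1cc(C[C@@H](C)[C@@H](C)Cc2cc(OC)c(O)c(OC)c2)cc(OC)c1O | target

**Step count**

Total: 11 steps. Longest linear sequence: 9 steps (1, 2, 3, 4, 7, 8, 9, 10, 11) from syringaldehyde; steps 5 and 6 form the side branch to the bromide.

**Steps most likely to fail**

Step 7. The cuprate may deprotonate the acidic C7′–H instead of adding. The copper-containing enolate may also be C-alkylated too slowly, so that proton transfer, double alkylation or coupling of the bromide with methylcopper species takes over. Fallback: setting out from 7, the cuprate addition alone is run (Me2CuLi, Et2O–THF, −78 °C, NH4Cl quench) to give rac-(4S,5S)-5-[4-(benzyloxy)-3,5-dimethoxyphenyl]-4-methyldihydrofuran-2(3H)-one F1. After isolation, its copper-free lithium enolate is formed with LiHMDS in THF at −78 °C and alkylated with 9 anti to the methyl group, coming back to the route at 11.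

Step 8. Hydrogenolysis may stop after O-debenzylation with the lactone C7′–O bond intact. Acid added to force it may ionise C7′ and cause Friedel–Crafts closure onto the other arene. Fallback: setting out from 11, LiAlH4 (THF, 0 °C) opens the lactone to rac-(1S,2S,3S)-1-[4-(benzyloxy)-3,5-dimethoxyphenyl]-3-[4-(benzyloxy)-3,5-dimethoxybenzyl]-2-methylbutane-1,4-diol F2, in which C9 is already at the alcohol level. Hydrogenolysis (H2, Pd/C, EtOH–AcOH) then removes the benzyl ethers and the C7′ hydroxyl, which the para-hydroxyaryl ring activates. Any tetrahydrofuran formed from the diol is itself a benzylic ether and would be cleaved to the same product. The fallback comes back at 13 and makes step 9 unnecessary.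

Step 10. The phosphonium reagent may be tied up by the two phenols, or the electron-rich phenol rings may attack the newly formed iodide intramolecularly, so that activation of the primary alcohol is unselective. Fallback: setting out from 13, the phenols are selectively re-benzylated (BnBr, K2CO3, acetone) to rac-(2S,3R)-2-[4-(benzyloxy)-3,5-dimethoxybenzyl]-4-[4-(benzyloxy)-3,5-dimethoxyphenyl]-3-methylbutan-1-ol F3. Tosylation (TsCl, pyridine) gives rac-(2S,3R)-2-[4-(benzyloxy)-3,5-dimethoxybenzyl]-4-[4-(benzyloxy)-3,5-dimethoxyphenyl]-3-methylbutyl 4-methylbenzenesulfonate F4. Hydride displacement (LiEt3BH, THF) gives meso-(2R,3S)-1,4-bis[4-(benzyloxy)-3,5-dimethoxyphenyl]-2,3-dimethylbutane F5, and hydrogenolysis (H2, Pd/C, EtOAc) comes back to the route at 15, bypassing 14 and step 11.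

**Further compounds**

F1 | step 7 | rac-(4S,5S)-5-[4-(benzyloxy)-3,5-dimethoxyphenyl]-4-methyldihydrofuran-2(3H)-one | O=C1C[C@H](C)[C@@H](c2cc(OC)c(OCc3ccccc3)c(OC)c2)O1
F2 | step 8 | rac-(1S,2S,3S)-1-[4-(benzyloxy)-3,5-dimethoxyphenyl]-3-[4-(benzyloxy)-3,5-dimethoxybenzyl]-2-methylbutane-1,4-diol | OC[C@@H](Cc1cc(OC)c(OCc2ccccc2)c(OC)c1)[C@H](C)[C@H](O)c1cc(OC)c(OCc2ccccc2)c(OC)c1
F3 | step 10 | rac-(2S,3R)-2-[4-(benzyloxy)-3,5-dimethoxybenzyl]-4-[4-(benzyloxy)-3,5-dimethoxyphenyl]-3-methylbutan-1-ol | OC[C@@H](Cc1cc(OC)c(OCc2ccccc2)c(OC)c1)[C@H](C)Cc1cc(OC)c(OCc2ccccc2)c(OC)c1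
F4 | step 10 | rac-(2S,3R)-2-[4-(benzyloxy)-3,5-dimethoxybenzyl]-4-[4-(benzyloxy)-3,5-dimethoxyphenyl]-3-methylbutyl 4-methylbenzenesulfonate | Cc1ccc(cc1)S(=O)(=O)OC[C@@H](Cc1cc(OC)c(OCc2ccccc2)c(OC)c1)[C@H](C)Cc1cc(OC)c(OCc2ccccc2)c(OC)c1
F5 | step 10 | meso-(2R,3S)-1,4-bis[4-(benzyloxy)-3,5-dimethoxyphenyl]-2,3-dimethylbutane | C[C@@H](Cc1cc(OC)c(OCc2ccccc2)c(OC)c1)[C@H](C)Cc1cc(OC)c(OCc2ccccc2)c(OC)c1
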